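All runs were computed with made-up constants, and the scatter is random.

The enzyme in the ochre flask, given half the [second substrate] of its near twin teal, ends with about twice the target: 8.5 % against 4.3 %. Grey, with the most second substrate, reads 2.2 %.

| flask | starting material | second substrate | capture agent | enzyme | remark | time |
|---|---|---|---|---|---|---|
| teal | 0.13 M | 0.13 M | 2.6 mM | 64 µM | run made earlier |  |
| ochre | 0.13 M | 0.065 M | 2.6 mM | 64 µM | run made earlier |  |
| grey | 0.13 M | 0.26 M | 2.6 mM | 64 µM | run made earlier |  |
| north-west | 0.13 M (fed, over 10 min) | 0.130 M | 2.60 mM | 64 µM | all else is in the flask from the start; the feed brings no volume worth counting | 50 min |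
| west | 0.13 M | 0.130 M | 2.60 mM | 64 µM | everything together at the start | 50 min |
| south-east | 0.13 M | 0.130 M (fed, over 10 min) | 2.60 mM | 64 µM | all else is in the flask from the start; the feed brings no volume worth counting | 50 min |
| south-west | 0.13 M | 0.130 M (in portions, 2, over 10 min) | 2.60 mM | 64 µM | first portion at the start, last at 10 min | 50 min |

- teal (time / min: target / %): 6.00: 4.2; 20.0: 4.4; 30.0: 3.7; 50.0: 4.3
- ochre (time / min: target / %): 10.0: 7.1; 20.0: 8.3; 30.0: 8.6; 40.0: 8.5
- grey (time / min: target / %): 5.00: 2.0; 15.0: 2.1; 25.0: 2.4; 40.0: 2.2

(readings scatter by 0.3 percentage points)



* the best flask by amount of target, in percent of the starting material charged; "all alike" if 1.5 percentage points covers them all (north-west / west / south-east / south-west / all alike)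
* amount of target at the end, in percent of the starting material charged, north-west
* amount of target at the end, in percent of the starting material charged, west
* amount of target at the end, in percent of the starting material charged, south-east
* amount of target at the end, in percent of the starting material charged, south-west

We read these plateaus as a pseudo-first-order loss of working enzyme, with a rate proportional to [second substrate]. Ochre gives the scale: 7.1 % at 10.0 min under a plateau of 8.5 % means a life of 5.54 min, read through a scatter of 0.3 percentage points. Multiplied by ochre's [second substrate], this life gives 0.360 M·min, the exposure allowance: the time integral of [second substrate] that cuts the working enzyme by a factor e. Ochre's first rate is then 0.0153 min⁻¹, as a fraction of the charge. At teal's [second substrate] the allowance lasts 2.77 min, which gives 4.24 %; teal took no part in this estimate, so its reading is a check.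

Our own reckoning follows. West repeats teal. South-east meets a rising [second substrate]; counted as a sharp budget, the allowance lasts 7.45 min, shorter than the feed, and gives 11.4 %. South-west starts at ochre's [second substrate], so we expect about ochre's plateau. We give north-west west's enzyme life, but its starting material arrives slowly. If the rate is first order in [starting material], which these runs do not test, we solve both ends and join them. A life long against the feed gives a working time equal to the life; a short one gives life squared over feed time. The join, life squared over feed time, multiplied by one minus exp(−feed time/life), gives 1.15 %.

The forecast names south-east, with 3 % for north-west, 4.2 % for west, 8.8 % for south-east and 7.7 % for south-west: “Target is not limited by substrate.” Its north-west is higher than ours, and its south-east lower.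

The flasks give 1.27 % in north-west, 4.50 % in west, 10.4 % in south-east and 7.97 % in south-west, so south-east is best.

    complex A ⇌ enzyme + target (K = 0.110 M, k = 2.90 s⁻¹)
    2 complex A ⇌ resting dimer, settled at all times (K = 17000 L mol⁻¹)
    second substrate + enzyme ⇌ complex B (K = 9.70 L mol⁻¹, k = 230 L mol⁻¹ s⁻¹)
    starting material + enzyme ⇌ complex A (K = 3.60 L mol⁻¹, k = 3100 L mol⁻¹ s⁻¹)
    complex B → enzyme + second product (k = 2.20 s⁻¹)
    capture agent + complex B → trapped intermediate (k = 4.80 L mol⁻¹ s⁻¹)

The allowance of 0.360 M·min lasts 2.77 min at north-west's charged [second substrate]; at 50.0 min in north-west the trapped intermediate holds >99.9 % of the catalyst, while 99 % of the starting material stands unbound. The gap of 9.1 points between south-east and north-west falls to 0 points without the reverse step from complex A to starting material and enzyme, and to 0.16 points without the binding of second substrate to enzyme. In the neighbour like north-west but with 0.052 M of second substrate, the allowance lasts 6.93 min, and the same join gives 5.62 %; the computed flask gives 5.31 %.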